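The numbers in the tables were computed with made-up constants, noise included.

Start from a one-step world: electrophile meets nucleophile, the nucleophile is in excess, and the electrophile falls with one steady first-order constant (pseudo-first-order).

- winter: electrophile 0.50 M; nucleophile 1.6 M; run made earlier
- flask: electrophile 0.50 M; time 25 h

winter run (percent of the electrophile charged)

| time / h | target / % | electrophile / % |
|---|---|---|
| 0.667 | 26.9 | 73.6 |
| 1.33 | 42.5 | 59.4 |
| 3.00 | 59.7 | 40.2 |
| 8.00 | 80.6 | 18.7 |

(scatter of a reading: 1 percentage point)

- the amount of nucleophile is what is sought; it is there from the start
- steps under discussion: electrophile + nucleophile -> acid set free + target; 2 nucleophile -> self-condensation product; nucleophile + acid set free <-> protonated nucleophile; acid set free -> by-product carried off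

- the concentration of nucleophile at which the part of the electrophile that has reacted at 25 h is just 70%, in M

Now look at what does not fit. The winter run charges 3.20 nucleophile per electrophile, and one-to-one use still leaves 1.19 M at 8.00 h. Yet the first-order constant falls from 0.460 /h over the first interval to 0.153 /h over the last, about a third.

To clear this up, divide the early constant by the charge and read k = 0.287 /M/h. The late constant then stands for free nucleophile near 0.533 M, less than those one-to-one leftovers. So watch free nucleophile, not the charge.

Define the exposure E as free nucleophile summed over time; reaching the wanted part takes E = 4.19 M·h.

Now reckon both ends. If time cost nothing, the charge must pay for the reaction and for one protonated nucleophile per acid: 0.700 M. If use cost nothing, holding E over 25 h takes 0.168 M. Joined, my estimate is 0.868 M.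

The forecast says 0.75 M, from 0.57 M to 1 M, lower than mine, on the ground of “capture with some acid escape”.

The flask gives 0.823 M.

    electrophile + nucleophile → acid set free + target (k = 0.00541 /M/min)
    2 nucleophile → self-condensation product (k = 9.88 × 10⁻⁴ /M/min)
    nucleophile + acid set free ⇌ protonated nucleophile, settled at all times (K = 465 /M)
    acid set free → by-product carried off (k = 0.00342 /min)

At that charge, 9.46% of the nucleophile is still free at 12.5 h, when 62.8% of the electrophile is used, and 4.98% at 25.0 h. Put the exposure to use on this flask: the electrophile used at 12.5 h stands for 82.1% of E, a share in which k cancels, so the stretch from 12.5 h to 25.0 h brings the remaining 17.9%.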